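The route disconnects the ketone carbonyl carbon from C1 of the fully substituted phloroglucinol ring (ring A). The key step is a Friedel–Crafts benzoylation of 1,3,5-trimethoxybenzene that runs on, in the same flask, into a chelation-directed double demethylation. The three ring CH positions of the precursor are equivalent, so only one ketone can form. The new carbonyl then guides AlCl3 to cleave exactly the two flanking methyl ethers (O2 and O6), while the para O4 methyl ether stays. One operation thus forms the aryl–carbonyl bond and sets the 2,6-dihydroxy-4-methoxy pattern. A double C-prenylation at the only free ring carbons, C3 and C5, finishes the target.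

Key step: step 1

Remark on the chemistry: ring A is numbered so that C1 carries the benzoyl group, C2 and C6 the hydroxyl groups, C3 and C5 the prenyl groups and C4 the methoxy group. The target has no stereocentre, and each side-chain alkene ends in two identical methyl groups, so no stereochemical element has to be set.

Step 1
Reactants: 1 1,3,5-trimethoxybenzene; 2 benzoyl chloride
Product: 5 cotoin (2,6-dihydroxy-4-methoxybenzophenone), via 2,4,6-trimethoxybenzophenone 3 (not isolated), via hydrocotoin 4 (not isolated)
Conditions: AlCl3 (1.1 equiv), PhCl, 0 °C; then AlCl3 (3 equiv), 90 °C; 1 M aq. HCl work-up
Reagents that add atoms: none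
Why: Friedel–Crafts acylation: the benzoyl chloride–AlCl3 complex attacks the electron-rich arene, whose three ring CH carbons are homotopic and each flanked by two methoxy-bearing carbons, so a single ketone should form, and its AlCl3 complex is too deactivated and too hindered for a second acylation. The closest known reaction type is the Friedel–Crafts acylation of polymethoxyarenes with ortho-demethylation by the same Lewis acid. On heating with excess AlCl3, the carbonyl oxygen and one ortho methoxy oxygen chelate aluminium, and chloride removes that methyl group by SN2 attack as chloromethane; the carbonyl then turns to the second ortho methoxy group and the process repeats, the phenols being held as ArOAlCl2 species until work-up. No ring is closed and no stereocentre is formed. The step needs site selectivity among three methyl ethers, and this is secured by the substrate itself: only O2 and O6 can form a six-membered chelate with the new carbonyl, whereas the O4 methyl ether has no such assistance and should survive.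

Step 2
Reactants: 5 cotoin; 6 prenyl bromide (1-bromo-3-methylbut-2-ene)
Product: 8 (2,6-dihydroxy-4-methoxy-3,5-bis(3-methylbut-2-en-1-yl)phenyl)(phenyl)methanone, via 3-prenylcotoin 7 (not isolated)
Conditions: prenyl bromide (2.3 equiv in all), 10% aq. KOH, 0 °C to rt; then cold 1 M HCl to pH 3
Reagents that add atoms: prenyl bromide (second equivalent), CC(C)=CCBr
Why: Two successive phenoxide C-alkylations (C-prenylation of an acylphloroglucinol by SN2 attack of a ring carbon on the allylic bromide, first at C3 to give the mono-prenyl compound and then at C5) should work because in water the phenoxide oxygens are shielded by hydrogen bonds, and C3 and C5, each ortho to one phenoxide oxygen and para to the other, are the only unsubstituted ring carbons.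

Compound list
1 | 1,3,5-trimethoxybenzene | COc1cc(OC)cc(OC)c1 | starting material
2 | benzoyl chloride | O=C(Cl)c1ccccc1 | starting material
3 | 2,4,6-trimethoxybenzophenone | COc1cc(OC)c(C(=O)c2ccccc2)c(OC)c1 | intermediate (not isolated)
4 | hydrocotoin, 2-hydroxy-4,6-dimethoxybenzophenone (in the flask as its ArOAlCl2 chelate) | COc1cc(O)c(C(=O)c2ccccc2)c(OC)c1 | intermediate (not isolated)
5 | cotoin, 2,6-dihydroxy-4-methoxybenzophenone | COc1cc(O)c(C(=O)c2ccccc2)c(O)c1 | intermediate
6 | prenyl bromide, 1-bromo-3-methylbut-2-ene | CC(C)=CCBr | starting material
7 | 3-prenylcotoin, (2,6-dihydroxy-4-methoxy-3-(3-methylbut-2-en-1-yl)phenyl)(phenyl)methanone | COc1cc(O)c(C(=O)c2ccccc2)c(O)c1CC=C(C)C | intermediate (not isolated)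
8 | (2,6-dihydroxy-4-methoxy-3,5-bis(3-methylbut-2-en-1-yl)phenyl)(phenyl)methanone | COc1c(CC=C(C)C)c(O)c(C(=O)c2ccccc2)c(O)c1CC=C(C)C | target

Total step count: 2
Longest linear sequence: 2 steps

Steps most likely to fail (the route has only two steps, so both are given, the riskier first):

1. Step 1. The demethylation may stop after the first ortho ether. Under the hot Lewis acid it may instead go on to the para ether, or the hindered ketone may lose its acyl group by protodeacylation. Fallback: selective masking in place of selective unmasking. It sets out from benzoyl chloride 2. Friedel–Crafts benzoylation of commercial phloroglucinol F1 (AlCl3, PhNO2, 60 °C) should give 2,4,6-trihydroxybenzophenone F2; again only one ketone is possible, because the three CH positions are equivalent. Mono-O-methylation with one equivalent of dimethyl sulfate (K2CO3, acetone, rt) should then take the O4 hydroxyl, which is the most acidic one (para to the carbonyl) and cannot hydrogen-bond to the carbonyl. The fallback comes back to the route at cotoin 5.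

2. Step 2. O-alkylation may compete with C-alkylation, a second prenyl group may enter at an already prenylated carbon with loss of aromaticity, or the second C-prenylation may stay incomplete. Fallback: ether formation followed by O-to-C migration in place of direct C-alkylation. It sets out from cotoin 5. Double O-prenylation with two equivalents of prenyl bromide 6 (K2CO3, DMF, 50 °C) should give 2,6-bis(prenyloxy)-4-methoxybenzophenone F3. Montmorillonite K10 clay (CH2Cl2, 0 °C) should then ionise each aryl prenyl ether and return the prenyl group to a ring carbon in a formal 1,3-shift. C3 and C5 are the only unsubstituted ring carbons, and each is ortho to one ether oxygen and para to the other, so ortho and para migration both lead to the same product. The fallback comes back to the route at target 8.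

Further compounds
F1 | step 1 | phloroglucinol (benzene-1,3,5-triol) | Oc1cc(O)cc(O)c1
F2 | step 1 | 2,4,6-trihydroxybenzophenone | O=C(c1ccccc1)c1c(O)cc(O)cc1O
F3 | step 2 | 2,6-bis(3-methylbut-2-en-1-yloxy)-4-methoxybenzophenone | COc1cc(OCC=C(C)C)c(C(=O)c2ccccc2)c(OCC=C(C)C)c1
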